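The route rests on the biaryl bond between C3' (ring B of the naringenin unit, ortho to the 4'-OH) and C8'' (ring A of the acacetin unit, flanked by O7'' and O1'', para to O5''). Ring B is carried dearomatised as an ortho-quinone diazide whose diazo carbon is C3'. A dirhodium catalyst converts it into an electrophilic quinoid carbene, which the unfunctionalised, innately most nucleophilic C8''–H of bis-MOM acacetin attacks. One neutral operation forges the bond, rearomatises ring B, unveils the 4'-OH and spares the base-labile (S)-C2 centre, set earlier by asymmetric conjugate addition to a chromone. Acetates silence the flavanone ring A.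

Key step: step 6

Locants: unprimed and singly primed positions belong to the flavanone (naringenin) unit. Doubly and triply primed positions belong to the flavone (acacetin) unit.

Assumption: the C3'–C8'' axis is taken as configurationally labile at room temperature (the target is written without an axial descriptor), so C2 is the only stereo-element to control.

Step 1
Reactants: 1 acacetin (5,7-dihydroxy-4'-methoxyflavone)
Product: 2 5,7-bis(methoxymethoxy)-2-(4-methoxyphenyl)-4H-chromen-4-one (5,7-di-O-MOM-acacetin)
Conditions: NaH, MOMCl, DMF, 0 °C to rt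
Reagents that add atoms: chloromethyl methyl ether (MOMCl), COCCl
Why: Williamson-type O-alkylation in which NaH deprotonates both phenols, including the chelated 5-OH, and the reactive chloromethyl ether caps them as electron-donating, acid-labile acetals.

Step 2
Reactants: 3 5,7-dihydroxy-4H-chromen-4-one
Product: 4 4-oxo-4H-chromene-5,7-diyl diacetate (5,7-diacetoxychromone)
Conditions: Ac2O, pyridine, DMAP (cat.), CH2Cl2, rt
Reagents that add atoms: acetic anhydride, CC(=O)OC(C)=O
Why: DMAP-catalysed O-acylation turns both phenols into acetates, which sharpen the chromone as a conjugate acceptor and later keep this ring A from acting as an aromatic nucleophile.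

Step 3
Reactants: 4 5,7-diacetoxychromone; 5 (4-hydroxy-3-nitrophenyl)boronic acid
Product: 6 (S)-2-(4-hydroxy-3-nitrophenyl)-4-oxochroman-5,7-diyl diacetate
Conditions: Pd(OCOCF3)2 (5 mol%), (R)-t-BuPyOx (6 mol%), NH4PF6 (30 mol%), H2O (5 equiv), ClCH2CH2Cl, 60 °C
Reagents that add atoms: none
Why: Asymmetric Hayashi–Miyaura-type conjugate addition under cationic divalent palladium (aryl transfer from boron, enantio-determining insertion of C2=C3 into the aryl–palladium bond, protonolysis of the palladium enolate), in which the tert-butyl group of the (R)-pyridine-oxazoline ligand is expected, by analogy with cyclic enones, to steer the aryl group to the Re face of C2 and so set the (S) configuration.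

Step 4
Reactants: 6 (S)-nitroflavanone diacetate
Product: 7 (S)-2-(3-amino-4-hydroxyphenyl)-4-oxochroman-5,7-diyl diacetate
Conditions: H2 (1 atm), Pd/C, EtOAc, rt; used at once
Reagents that add atoms: none
Why: Heterogeneous catalytic hydrogenation reduces the nitro group much faster than the aryl ketone or the benzylic C2–O1 bond, and the neutral medium leaves the acetates and C2 untouched.

Step 5
Reactants: 7 (S)-aminophenol diacetate
Product: 9 (S)-2-(3-diazo-4-oxocyclohexa-1,5-dien-1-yl)-4-oxochroman-5,7-diyl diacetate (ortho-quinone diazide), via diazonium tetrafluoroborate 8 (not isolated)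
Conditions: t-BuONO, 48% aq HBF4, MeCN, 0 °C; then CH2Cl2, cold sat. aq NaHCO3, dark
Reagents that add atoms: tert-butyl nitrite, CC(C)(C)ON=O (second nitrogen of 8 and 9); tetrafluoroboric acid, [H+].F[B-](F)(F)F (counter-ion of 8 only)
Why: Diazotisation of the arylamine followed by deprotonation of the strongly acidified ortho-OH gives the neutral diazo ketone, and the brief cold bicarbonate contact is too mild for acetate cleavage or retro-oxa-Michael opening at C2.

Step 6
Reactants: 2 5,7-di-O-MOM-acacetin; 9 (S)-ortho-quinone diazide
Product: 10 (S)-2-{4-hydroxy-3-[5,7-bis(methoxymethoxy)-2-(4-methoxyphenyl)-4-oxo-4H-chromen-8-yl]phenyl}-4-oxochroman-5,7-diyl diacetate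
Conditions: Rh2(esp)2 (2 mol%; esp = α,α,α',α'-tetramethyl-1,3-benzenedipropanoate), 2 (2 equiv), 4 Å MS, PhCF3, 60 °C, slow addition of 9, dark
Reagents that add atoms: none
Why: Rh2(esp)2 expels N2 from 9 to give an electrophilic rhodium quinoid carbene centred on C3'; C8'' of 2, pushed by O7'', O1'' and O5'', attacks it in Friedel–Crafts fashion, and loss of rhodium with a proton shift from C8'' to O4' rearomatises both rings and delivers the free 4'-phenol. The closest known reaction type is the dirhodium- or iron-catalysed direct arylation of electron-rich arenes with ortho-quinone diazides (diazonaphthoquinones) and para-quinone diazides to hydroxybiaryls, a formal aromatic C–H insertion of a carbene. No ring is closed and no stereocentre is created; the new axis carries only OH, OMOM and the tied-back O1'' as ortho groups and is not treated as a stereo-element. The existing (S)-C2 centre should survive because the medium is neutral and aprotic, so the retro-oxa-Michael opening to the chalcone has no base to start it. Chemoselectivity between the two phloroglucinol-type rings is secured by the protecting groups: three alkoxy-type donors make ring A of 2 the best nucleophile present, while the two acetates leave ring A of 9 and of 10 too electron-poor to compete. Site selectivity for C8'' over C6'' follows the usual preference of 5,7-dialkoxyflavones in electrophilic substitution and is reinforced sterically (C6'' sits between two freely rotating OMOM groups), and O–H insertion into the product phenol is held back by slow addition of 9 to an excess of 2.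

Step 7
Reactants: 10 protected biflavonoid
Product: 11 (2S)-2,3-dihydropodocarpusflavone A
Conditions: HCl (ca. 2 M) in MeOH, 45 °C
Reagents that add atoms: none
Why: Acid-catalysed acetal exchange and transesterification with methanol remove both MOM and both acetyl groups in one operation, the aryl methyl ether is inert, and the acidic medium avoids the phenoxide-triggered ring opening to the chalcone that would racemise C2.

Compound list
1 | acacetin | COc1ccc(-c2cc(=O)c3c(O)cc(O)cc3o2)cc1 | starting material
2 | 5,7-bis(methoxymethoxy)-2-(4-methoxyphenyl)-4H-chromen-4-one | COc1ccc(-c2cc(=O)c3c(OCOC)cc(OCOC)cc3o2)cc1 | intermediate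
3 | 5,7-dihydroxy-4H-chromen-4-one | O=c1ccoc2cc(O)cc(O)c12 | starting material
4 | 4-oxo-4H-chromene-5,7-diyl diacetate | O=c1ccoc2cc(OC(C)=O)cc(OC(C)=O)c12 | intermediate
5 | (4-hydroxy-3-nitrophenyl)boronic acid | OB(O)c1ccc(O)c([N+](=O)[O-])c1 | starting material
6 | (S)-2-(4-hydroxy-3-nitrophenyl)-4-oxochroman-5,7-diyl diacetate | O=[N+]([O-])c1cc([C@@H]2CC(=O)c3c(OC(C)=O)cc(OC(C)=O)cc3O2)ccc1O | intermediate
7 | (S)-2-(3-amino-4-hydroxyphenyl)-4-oxochroman-5,7-diyl diacetate | Nc1cc([C@@H]2CC(=O)c3c(OC(C)=O)cc(OC(C)=O)cc3O2)ccc1O | intermediate
8 | (S)-5-(5,7-diacetoxy-4-oxochroman-2-yl)-2-hydroxybenzenediazonium tetrafluoroborate (not isolated) | N#[N+]c1cc([C@@H]2CC(=O)c3c(OC(C)=O)cc(OC(C)=O)cc3O2)ccc1O.F[B-](F)(F)F | intermediate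
9 | (S)-2-(3-diazo-4-oxocyclohexa-1,5-dien-1-yl)-4-oxochroman-5,7-diyl diacetate | [N-]=[N+]=C1C=C([C@@H]2CC(=O)c3c(OC(C)=O)cc(OC(C)=O)cc3O2)C=CC1=O | intermediate
10 | (S)-2-{4-hydroxy-3-[5,7-bis(methoxymethoxy)-2-(4-methoxyphenyl)-4-oxo-4H-chromen-8-yl]phenyl}-4-oxochroman-5,7-diyl diacetate | COc1ccc(-c2cc(=O)c3c(OCOC)cc(OCOC)c(-c4cc([C@@H]5CC(=O)c6c(OC(C)=O)cc(OC(C)=O)cc6O5)ccc4O)c3o2)cc1 | intermediate
11 | (2S)-2,3-dihydropodocarpusflavone A | COc1ccc(-c2cc(=O)c3c(O)cc(O)c(-c4cc([C@@H]5CC(=O)c6c(O)cc(O)cc6O5)ccc4O)c3o2)cc1 | target

Total step count: 7. Longest linear sequence: 6 steps (3 → 4 → 6 → 7 → 9 → 10 → 11).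

Steps most likely to fail

Step 6. The carbene may be diverted in several ways:
- attack at C6'' or C3'' of the flavone;
- ylide formation at the pyranone carbonyl;
- O–H insertion into the newly formed phenol;
- Wolff-type ring contraction of ring B.

The fallback replaces the C–H functionalisation by a cross-coupling whose regiochemistry is fixed by boron. It sets out from 2 and 7 and comes back at 10. Compound 2 is iodinated at C8 (NIS, DMF, rt) to 8-iodo-5,7-bis(methoxymethoxy)-2-(4-methoxyphenyl)-4H-chromen-4-one F1. Miyaura borylation (PdCl2(dppf), B2pin2, KOAc, dioxane, 90 °C) gives the 8-pinacolboronate F2, and KHF2 in aqueous MeOH gives the potassium 8-trifluoroborate F3. Amine 7 is diazotised as in step 5, but salt 8 is precipitated with Et2O and isolated without the bicarbonate wash. A base-free Suzuki–Miyaura coupling of the arenediazonium salt 8 with F3 (Pd(OAc)2, dioxane–MeOH, rt) should then give 10. Neither the acetates nor C2 are exposed to base.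

Step 3. Transmetallation of the electron-poor, acidic boronic acid 5 may be slow, so that protodeboronation and hydrolytic loss of the 5-acetate outrun the conjugate addition. The fallback moves the introduction of nitrogen to after the C–C bond formation. It sets out from 4 and comes back at 6. Compound 4 is combined, with the same catalyst, with 4-hydroxyphenylboronic acid, an electron-rich donor that transmetallates readily, to give (S)-5,7-di-O-acetylnaringenin F4. The only free phenol ring is then mononitrated ortho to the OH with t-BuONO in THF at rt, which gives 6. The two ortho positions are equivalent and ring A is muted by its acetates.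

Step 7. Transesterification of the acetates may be slow and force a long acid exposure. That would allow erosion of configuration through reversible ionisation of the C2–O1 bond, assisted by the 4'-OH. The fallback separates the two deprotections by mechanism. It sets out from 10 and comes back at 11. The acetates are removed first under neutral conditions (NH4OAc, aqueous MeOH, rt) to give the 5'',7''-di-O-MOM ether of the target F5. After that only the fast acetal exchange (HCl in MeOH, rt, short contact) is needed to reach 11.

Further compounds
F1 | step 6 | 8-iodo-5,7-bis(methoxymethoxy)-2-(4-methoxyphenyl)-4H-chromen-4-one | COCOc1cc(OCOC)c2c(=O)cc(-c3ccc(OC)cc3)oc2c1I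
F2 | step 6 | 5,7-bis(methoxymethoxy)-2-(4-methoxyphenyl)-8-(4,4,5,5-tetramethyl-1,3,2-dioxaborolan-2-yl)-4H-chromen-4-one | COCOc1cc(OCOC)c2c(=O)cc(-c3ccc(OC)cc3)oc2c1B4OC(C)(C)C(C)(C)O4
F3 | step 6 | potassium [5,7-bis(methoxymethoxy)-2-(4-methoxyphenyl)-4-oxo-4H-chromen-8-yl]trifluoroborate | COCOc1cc(OCOC)c2c(=O)cc(-c3ccc(OC)cc3)oc2c1[B-](F)(F)F.[K+]
F4 | step 3 | (S)-2-(4-hydroxyphenyl)-4-oxochroman-5,7-diyl diacetate | Oc1ccc([C@@H]2CC(=O)c3c(OC(C)=O)cc(OC(C)=O)cc3O2)cc1
F5 | step 7 | (2S)-5'',7''-di-O-(methoxymethyl)-2,3-dihydropodocarpusflavone A | COc1ccc(-c2cc(=O)c3c(OCOC)cc(OCOC)c(-c4cc([C@@H]5CC(=O)c6c(O)cc(O)cc6O5)ccc4O)c3o2)cc1
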